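## Retrosynthetic overview

- **Feature:** ring B is a 1,2,3,4-substituted resorcinol (C1 enone carbon, C2–OMe, C3 prenyl, C4–OH, C5 and C6 H). Its two meta oxygens flank the prenyl carbon. A vinylketene (C=O becomes C2–O) and an ynol ether (C–O becomes C4–O, alkyne substituent goes to C3) deliver exactly this pattern.
- **Last disconnections:** three O–Si bonds (one fluoride step) and the enone Cα=Cβ bond (directed aldol addition and dehydration of a ring A methyl ketone with a ring B aldehyde). Ring A is bought.
- **Ring B aldehyde:** it comes from O2-methylation and acetal hydrolysis of a phenol with OH at C2, OSi(iPr)3 at C4 and CH(OMe)2 at C1.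
- **That phenol:** it comes from benzannulation (bonds C2–C3, C4–C5, C1–C2) of an acetal-bearing diazo enone and a prenyl siloxyalkyne. Ring B is the only ring formed.
- **Precursors:** the diazo enone comes from Wittig olefination and deacylative diazo transfer. The siloxyalkyne comes from prenyl bromide and ethynyl Grignard reagent, then acetylide oxidation and O-silylation.

Key step: step 5

Assumption: 1 is used as the commercial 60 wt % aqueous solution and 8 as the commercial 0.5 M solution in THF. The target has no stereocentre, and its only stereo-element, the E alkene, is set in step 10.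

## Route

Step 1
Reactants: 1 2,2-dimethoxyacetaldehyde; 2 1-(triphenylphosphoranylidene)propan-2-one
Product: 3 (E)-5,5-dimethoxypent-3-en-2-one
Conditions: 2 (1.05 equiv), CH2Cl2, rt
Reagents that add atoms: none
Why: Wittig olefination with a stabilised acyl ylide tolerates the water of the aldehyde solution and should give the E enone through the reversible, thermodynamically steered oxaphosphetane pathway.

Step 2
Reactants: 3 (E)-5,5-dimethoxypent-3-en-2-one
Product: 6 (E)-1-diazo-5,5-dimethoxypent-3-en-2-one, via lithium enolate 4 (not isolated), via trifluoroacetyl diketone 5 (not isolated)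
Conditions: LiN(SiMe3)2, THF, −78 °C; CF3CO2CH2CF3, −78 °C; brief cold 5% aq HCl wash; then MsN3, Et3N, H2O (1 equiv), MeCN, rt; product kept cold and dark and used at once
Reagents that add atoms: methanesulfonyl azide, CS(=O)(=O)N=[N+]=[N-] (the N2 unit of 6); 2,2,2-trifluoroethyl trifluoroacetate, O=C(OCC(F)(F)F)C(F)(F)F (CF3CO, held only in 5); LiN(SiMe3)2, [Li]N([Si](C)(C)C)[Si](C)(C)C (Li, held only in 4)
Why: Kinetic deprotonation at the methyl group and Claisen-type trifluoroacetylation activate that carbon for a detrifluoroacetylative (Regitz-type deacylative) diazo transfer under mild amine base, the standard way to diazo ketones of enones, and the electron-poor allylic acetal and the E alkene are not affected.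

Step 3
Reactants: 7 1-bromo-3-methylbut-2-ene (prenyl bromide); 8 ethynylmagnesium bromide
Product: 9 5-methylhex-4-en-1-yne
Conditions: 8 (1.5 equiv), CuCl (5 mol %), THF, 0 °C → rt; aq NH4Cl; pentane; fractional distillation
Reagents that add atoms: none
Why: Copper-catalysed allylation of an alkynyl Grignard reagent takes place in the SN2 sense at the unhindered primary carbon of prenyl bromide, and the excess of 8 holds back double alkylation.

Step 4
Reactants: 9 5-methylhex-4-en-1-yne
Product: 12 triisopropyl[(5-methylhex-4-en-1-yn-1-yl)oxy]silane, via lithium acetylide 10 (not isolated), via lithium ynolate 11 (not isolated)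
Conditions: n-BuLi (1.0 equiv), THF, −78 °C; t-BuOOLi (from anhydrous t-BuOOH and LiN(SiMe3)2, THF, −78 °C), −78 → 0 °C; iPr3SiOTf, −78 → 0 °C; pentane/aq NaHCO3; rapid filtration through SiO2 (hexane)
Reagents that add atoms: tert-butyl hydroperoxide, CC(C)(C)OO (the ynol oxygen); triisopropylsilyl triflate, CC(C)[Si](OS(=O)(=O)C(F)(F)F)(C(C)C)C(C)C; n-butyllithium, [Li]CCCC (Li, held only in 10 and 11)
Why: Electrophilic oxygen transfer from lithium tert-butyl peroxide to a lithium acetylide is an established ynolate synthesis, the bulky and hard silyl triflate silylates 11 on oxygen rather than on carbon, and one equivalent of n-BuLi at −78 °C removes only the alkyne C–H, so the skipped enyne stays in place.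

Step 5
Reactants: 6 (E)-1-diazo-5,5-dimethoxypent-3-en-2-one; 12 triisopropyl[(5-methylhex-4-en-1-yn-1-yl)oxy]silane
Product: 17 6-(dimethoxymethyl)-2-(3-methylbut-2-enyl)-3-(triisopropylsilyloxy)phenol, via vinylketene 13 (not isolated), via vinylcyclobutenone 14 (not isolated), via dienylketene 15 (not isolated), via cyclohexadienone 16 (not isolated)
Conditions: 6 (1 equiv), 12 (1.3 equiv), degassed ClCH2CH2Cl (0.15 M), hν 254 nm (low-pressure Hg lamps, quartz), rt, until 6 is consumed; then reflux (83 °C) in the dark; SiO2 deactivated with Et3N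
Reagents that add atoms: none
Why: Light expels N2 from 6 and the alkenyl group shifts to the diazo carbon (photo-Wolff rearrangement) to give vinylketene 13, whose carbonyl carbon (future C2) bonds to the prenyl-bearing nucleophilic carbon of 12 (future C3) and whose α-carbon (future C5) bonds to the siloxy carbon (future C4) in a (2+2) cycloaddition that gives 14. Light or heat opens 14 by reversible 4π electrocyclic cleavage of the C2–C5 bond to dienylketene 15; only the isomer whose alkenyl arm points towards the ketene reacts on, closing ring B by thermal disrotatory 6π electrocyclization between ketene carbon C2 and the acetal-bearing alkene terminus C1, and enolisation of 16 gives phenol 17. This is the Danheiser benzannulation in its diazo ketone form with a siloxyalkyne partner, a known route to resorcinol monosilyl ethers. No stereocentre remains, since the sp3 carbons of 14 and 16 are transient, racemic and end as arene carbons. The step needs regioselectivity, which the matched polarity of ketene (electrophilic carbonyl carbon) and ynol ether (nucleophilic β-carbon) secures, and chemoselectivity for the alkyne over the trisubstituted prenyl alkene, which the much higher reactivity of the oxygen-activated triple bond towards ketenes secures. Because O2 stems from the ketene carbonyl (free OH) and O4 from 12 (silyl ether), the two meta oxygens emerge differentiated, and the neutral medium spares the acetal and the skipped alkene.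

Step 6
Reactants: 17 6-(dimethoxymethyl)-2-(3-methylbut-2-enyl)-3-(triisopropylsilyloxy)phenol
Product: 18 [4-(dimethoxymethyl)-3-methoxy-2-(3-methylbut-2-enyl)phenoxy]triisopropylsilane
Conditions: MeI (3 equiv), K2CO3 (2 equiv), dry acetone, reflux
Reagents that add atoms: iodomethane, CI
Why: Williamson O-methylation can reach only the single free hydroxyl at C2, the acetal is inert to base, and the silyl ether on a ring that still lacks an electron-withdrawing group withstands anhydrous carbonate and cannot migrate to the meta oxygen.

Step 7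
Reactants: 18 [4-(dimethoxymethyl)-3-methoxy-2-(3-methylbut-2-enyl)phenoxy]triisopropylsilane
Product: 19 2-methoxy-3-(3-methylbut-2-enyl)-4-(triisopropylsilyloxy)benzaldehyde
Conditions: pyridinium p-toluenesulfonate (10 mol %), acetone–H2O, rt
Reagents that add atoms: water, O
Why: Acid-catalysed acetal hydrolysis is very fast for a benzylic acetal on an ortho,para-dioxygenated ring, so a weak acid suffices that leaves the aryl silyl ether and the prenyl group (no free ortho hydroxyl, hence no chroman closure) untouched.

Step 8
Reactants: 20 3,4-dihydroxyacetophenone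
Product: 21 1-[3,4-bis(tert-butyldimethylsilyloxy)phenyl]ethan-1-one
Conditions: t-BuMe2SiCl (2.5 equiv), imidazole (5 equiv), DMF, rt
Reagents that add atoms: tert-butyldimethylsilyl chloride, CC(C)(C)[Si](C)(C)Cl
Why: Imidazole-promoted silylation of both catechol hydroxyls is routine and puts all three phenols of the final chalcone under fluoride-labile groups, so no acid is needed at the end.

Step 9
Reactants: 21 1-[3,4-bis(tert-butyldimethylsilyloxy)phenyl]ethan-1-one; 19 2-methoxy-3-(3-methylbut-2-enyl)-4-(triisopropylsilyloxy)benzaldehyde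
Product: 23 rac-1-[3,4-bis(tert-butyldimethylsilyloxy)phenyl]-3-hydroxy-3-[2-methoxy-3-(3-methylbut-2-enyl)-4-(triisopropylsilyloxy)phenyl]propan-1-one, via lithium enolate 22 (not isolated)
Conditions: 21, LiN(SiMe3)2 (1.05 equiv), THF, −78 °C; 19, −78 °C; AcOH in THF at −78 °C
Reagents that add atoms: LiN(SiMe3)2, [Li]N([Si](C)(C)C)[Si](C)(C)C (Li, held only in 22)
Why: Directed aldol addition of the preformed enolate to the non-enolisable aldehyde avoids the hydroxide or alkoxide of a classical Claisen–Schmidt condensation, which would strip the aryl silyl ethers (first of all the one para to the formyl group), and the carbinol centre forms without control as a racemate because step 10 erases it.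

Step 10
Reactants: 23 rac-aldol adduct
Product: 25 (E)-1-[3,4-bis(tert-butyldimethylsilyloxy)phenyl]-3-[2-methoxy-3-(3-methylbut-2-enyl)-4-(triisopropylsilyloxy)phenyl]prop-2-en-1-one, via mesylate 24 (not isolated)
Conditions: MsCl (1.5 equiv), Et3N (4 equiv), CH2Cl2, 0 °C → rt
Reagents that add atoms: methanesulfonyl chloride, CS(=O)(=O)Cl (MeSO2, held only in 24)
Why: Mesylation of the electron-rich benzylic alcohol followed by E1cB elimination through the ketone enolate gives the conjugated enone, and the E geometry follows from the arrangement with aryl and aroyl groups apart, which is strongly preferred for chalcones.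

Step 11
Reactants: 25 tris-silylated chalcone
Product: 26 licoagrochalcone C, (E)-1-(3,4-dihydroxyphenyl)-3-[4-hydroxy-2-methoxy-3-(3-methylbut-2-enyl)phenyl]prop-2-en-1-one
Conditions: Bu4NF (3.5 equiv), AcOH (3.5 equiv), THF, 0 °C → rt, argon
Reagents that add atoms: none
Why: Fluoride-induced desilylation cleaves all three aryl silyl ethers at once (strong Si–F bond, good phenoxide leaving groups), the acetic acid buffer keeps the catechol protonated and so guards it from air oxidation, and the absence of strong acid spares the ortho-prenylphenol from chroman closure and leaves the E alkene unchanged.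

## Compound list

1 | 2,2-dimethoxyacetaldehyde | COC(OC)C=O | starting material
2 | 1-(triphenylphosphoranylidene)propan-2-one | CC(=O)C=P(c1ccccc1)(c1ccccc1)c1ccccc1 | starting material
3 | (E)-5,5-dimethoxypent-3-en-2-one | COC(OC)/C=C/C(C)=O | intermediate
4 | lithium (E)-5,5-dimethoxypenta-1,3-dien-2-olate (kinetic enolate of 3) | [Li]OC(=C)/C=C/C(OC)OC | intermediate
5 | (E)-1,1,1-trifluoro-7,7-dimethoxyhept-5-ene-2,4-dione | COC(OC)/C=C/C(=O)CC(=O)C(F)(F)F | intermediate
6 | (E)-1-diazo-5,5-dimethoxypent-3-en-2-one | COC(OC)/C=C/C(=O)C=[N+]=[N-] | intermediate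
7 | 1-bromo-3-methylbut-2-ene | CC(C)=CCBr | starting material
8 | ethynylmagnesium bromide | C#C[Mg]Br | starting material
9 | 5-methylhex-4-en-1-yne | C#CCC=C(C)C | intermediate
10 | (5-methylhex-4-en-1-yn-1-yl)lithium | [Li]C#CCC=C(C)C | intermediate
11 | lithium 5-methylhex-4-en-1-yn-1-olate | [Li]OC#CCC=C(C)C | intermediate
12 | triisopropyl[(5-methylhex-4-en-1-yn-1-yl)oxy]silane | CC(C)=CCC#CO[Si](C(C)C)(C(C)C)C(C)C | intermediate
13 | (E)-5,5-dimethoxypenta-1,3-dien-1-one | COC(OC)/C=C/C=C=O | intermediate
14 | rac-4-[(E)-3,3-dimethoxyprop-1-enyl]-2-(3-methylbut-2-enyl)-3-(triisopropylsilyloxy)cyclobut-2-en-1-one | O=C1C(CC=C(C)C)=C(O[Si](C(C)C)(C(C)C)C(C)C)C1/C=C/C(OC)OC | intermediate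
15 | (3E,5E)-7,7-dimethoxy-2-(3-methylbut-2-enyl)-3-(triisopropylsilyloxy)hepta-1,3,5-trien-1-one | O=C=C(CC=C(C)C)/C(O[Si](C(C)C)(C(C)C)C(C)C)=C\C=C\C(OC)OC | intermediate
16 | rac-6-(dimethoxymethyl)-2-(3-methylbut-2-enyl)-3-(triisopropylsilyloxy)cyclohexa-2,4-dien-1-one | O=C1C(CC=C(C)C)=C(O[Si](C(C)C)(C(C)C)C(C)C)C=CC1C(OC)OC | intermediate
17 | 6-(dimethoxymethyl)-2-(3-methylbut-2-enyl)-3-(triisopropylsilyloxy)phenol | COC(OC)c1ccc(O[Si](C(C)C)(C(C)C)C(C)C)c(CC=C(C)C)c1O | intermediate
18 | [4-(dimethoxymethyl)-3-methoxy-2-(3-methylbut-2-enyl)phenoxy]triisopropylsilane | COc1c(C(OC)OC)ccc(O[Si](C(C)C)(C(C)C)C(C)C)c1CC=C(C)C | intermediate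
19 | 2-methoxy-3-(3-methylbut-2-enyl)-4-(triisopropylsilyloxy)benzaldehyde | COc1c(C=O)ccc(O[Si](C(C)C)(C(C)C)C(C)C)c1CC=C(C)C | intermediate
20 | 3,4-dihydroxyacetophenone | CC(=O)c1ccc(O)c(O)c1 | starting material
21 | 1-[3,4-bis(tert-butyldimethylsilyloxy)phenyl]ethan-1-one | CC(=O)c1ccc(O[Si](C)(C)C(C)(C)C)c(O[Si](C)(C)C(C)(C)C)c1 | intermediate
22 | lithium 1-[3,4-bis(tert-butyldimethylsilyloxy)phenyl]ethen-1-olate | [Li]OC(=C)c1ccc(O[Si](C)(C)C(C)(C)C)c(O[Si](C)(C)C(C)(C)C)c1 | intermediate
23 | rac-1-[3,4-bis(tert-butyldimethylsilyloxy)phenyl]-3-hydroxy-3-[2-methoxy-3-(3-methylbut-2-enyl)-4-(triisopropylsilyloxy)phenyl]propan-1-one | COc1c(C(O)CC(=O)c2ccc(O[Si](C)(C)C(C)(C)C)c(O[Si](C)(C)C(C)(C)C)c2)ccc(O[Si](C(C)C)(C(C)C)C(C)C)c1CC=C(C)C | intermediate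
24 | rac-methanesulfonate of 23 | COc1c(C(CC(=O)c2ccc(O[Si](C)(C)C(C)(C)C)c(O[Si](C)(C)C(C)(C)C)c2)OS(C)(=O)=O)ccc(O[Si](C(C)C)(C(C)C)C(C)C)c1CC=C(C)C | intermediate
25 | (E)-1-[3,4-bis(tert-butyldimethylsilyloxy)phenyl]-3-[2-methoxy-3-(3-methylbut-2-enyl)-4-(triisopropylsilyloxy)phenyl]prop-2-en-1-one | COc1c(/C=C/C(=O)c2ccc(O[Si](C)(C)C(C)(C)C)c(O[Si](C)(C)C(C)(C)C)c2)ccc(O[Si](C(C)C)(C(C)C)C(C)C)c1CC=C(C)C | intermediate
26 | licoagrochalcone C | COc1c(/C=C/C(=O)c2ccc(O)c(O)c2)ccc(O)c1CC=C(C)C | target

## Step count and risks

Total step count: 11.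

Longest linear sequence: 8 steps (1, 2, 5, 6, 7, 9, 10, 11). The arm through steps 3 and 4 has the same length.

### Step 5 (key step)

**What may go wrong.** The short-lived aldoketene may dimerise, or be captured by moisture or by the phenolic product, before it meets the alkyne. The growing arene screens the light. Long irradiation can scramble the alkene geometry or start light-induced cyclisation of the ortho-prenylphenol.

**Fallback.** An isolable ketene and an anionic partner replace the transient ketene and the neutral alkyne. The fallback sets out from 6 and 12 and comes back at 17.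
- Compound 6 is silylated on carbon (iPr3SiOTf, iPr2NEt, Et2O–hexane, 0 °C → rt) to (E)-1-diazo-5,5-dimethoxy-1-(triisopropylsilyl)pent-3-en-2-one F1.
- Photo-Wolff rearrangement (300 nm, hexane) turns it into the storable silyl-stabilised ketene (E)-5,5-dimethoxy-2-(triisopropylsilyl)penta-1,3-dien-1-one F2, which is purified with no phenol present.
- Ynolate 11 is set free from purified 12 with MeLi (THF, 0 °C → rt) and combined with F2 at −78 °C → rt.
- C-acylation of the ynolate gives the lithium 3-oxidodienylketene F3, which closes by 6π electrocyclization.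
- Tautomerisation and a 1,3 carbon-to-oxygen silyl shift follow. O4 now stems from the ketene and takes up the silyl group, and O2 stems from the ynolate. Protonation should give 17.

### Step 4

**What may go wrong.** The doubly activated CH2 may be metalated, with drift to a conjugated vinylallene. Oxygen transfer may be sluggish. Silylation may occur on carbon instead of oxygen. The ynol ether may hydrolyse on silica.

**Fallback.** The ynolate is made by Kowalski-type ester homologation instead of acetylide oxidation. No numbered compound is carried over, and 7 to 10 are not needed. The fallback sets out from purchased ethyl 4-methylpent-3-enoate F4 and comes back at ynolate 11, which is silylated to 12 as in step 4.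
- LiCHBr2 (CH2Br2, lithium 2,2,6,6-tetramethylpiperidide, THF, −78 °C) adds to the ester, and loss of ethoxide gives lithium 1,1-dibromo-5-methylhexa-1,4-dien-2-olate F5.
- n-BuLi then effects bromine–lithium exchange, and on warming the prenyl group shifts from the former carbonyl carbon to the carbenoid carbon.
- The group R of RCO2Et ends up on the alkyne, so the C6 acid ester is required. The next homologue, a 5-methylhex-4-enoate, would put a homoprenyl chain on C3.

### Step 9

**What may go wrong.** The aldol addition may reverse with this electron-rich, doubly ortho-substituted aldehyde on warming or work-up, and silyl groups may be lost or transferred to the aldolate.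

**Fallback.** A thermodynamically driven Claisen–Schmidt condensation on base-stable acetal-type ethers replaces the directed aldol. The fallback sets out from 19 and 20 and comes back at 26.
- Compound 19 is desilylated (Bu4NF, THF, 0 °C) to 4-hydroxy-2-methoxy-3-(3-methylbut-2-enyl)benzaldehyde F6.
- F6 is protected (MOMCl, iPr2NEt, CH2Cl2) as 2-methoxy-4-(methoxymethoxy)-3-(3-methylbut-2-enyl)benzaldehyde F7.
- Compound 20 is converted in the same way into 1-[3,4-bis(methoxymethoxy)phenyl]ethan-1-one F8.
- KOH in EtOH at rt condenses F7 and F8 to the tris(methoxymethyl) chalcone F9.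
- Dilute HCl in MeOH at rt, stopped early to limit chroman closure, should release 26.

## Further compounds

F1 | step 5 | (E)-1-diazo-5,5-dimethoxy-1-(triisopropylsilyl)pent-3-en-2-one | COC(OC)/C=C/C(=O)C(=[N+]=[N-])[Si](C(C)C)(C(C)C)C(C)C
F2 | step 5 | (E)-5,5-dimethoxy-2-(triisopropylsilyl)penta-1,3-dien-1-one | COC(OC)/C=C/C(=C=O)[Si](C(C)C)(C(C)C)C(C)C
F3 | step 5 | lithium (3Z,5E)-7,7-dimethoxy-2-(3-methylbut-2-enyl)-1-oxo-4-(triisopropylsilyl)hepta-1,3,5-trien-3-olate | O=C=C(CC=C(C)C)/C(O[Li])=C(\C=C\C(OC)OC)[Si](C(C)C)(C(C)C)C(C)C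
F4 | step 4 | ethyl 4-methylpent-3-enoate (purchased) | CCOC(=O)CC=C(C)C
F5 | step 4 | lithium 1,1-dibromo-5-methylhexa-1,4-dien-2-olate | [Li]OC(CC=C(C)C)=C(Br)Br
F6 | step 9 | 4-hydroxy-2-methoxy-3-(3-methylbut-2-enyl)benzaldehyde | COc1c(C=O)ccc(O)c1CC=C(C)C
F7 | step 9 | 2-methoxy-4-(methoxymethoxy)-3-(3-methylbut-2-enyl)benzaldehyde | COCOc1ccc(C=O)c(OC)c1CC=C(C)C
F8 | step 9 | 1-[3,4-bis(methoxymethoxy)phenyl]ethan-1-one | COCOc1ccc(C(C)=O)cc1OCOC
F9 | step 9 | (E)-1-[3,4-bis(methoxymethoxy)phenyl]-3-[2-methoxy-4-(methoxymethoxy)-3-(3-methylbut-2-enyl)phenyl]prop-2-en-1-one | COCOc1ccc(/C=C/C(=O)c2ccc(OCOC)c(OCOC)c2)c(OC)c1CC=C(C)C
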